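**Preacredinone A (10) by a chromium carbene benzannulation that builds ring B from open-chain pieces**

## The problem

Preacredinone A (10) is an achiral benzophenone. Ring A is a 2,6-dimethoxyphenyl group. Ring B is a pentasubstituted benzene, numbered here C1 (bears the ketone), C2 (OH), C3 (H), C4 (CH3), C5 (OCH3) and C6 (CH2OAc). There is no stereocentre, so the difficulty lies in connectivity and congestion: a diaryl ketone with all four ortho positions occupied, and a ring B with five different substituents in a fixed order. The two oxygens of ring B are para to each other (C2 and C5) and must be told apart, one free and one methylated. Several groups forbid rough treatment: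
- the primary benzylic acetate on an electron-rich ring can solvolyse or migrate to the C2 phenol, and the free alcohol would close onto the ketone as a lactol;
- the aryl methyl ethers ortho to the ketone are cleaved by strong Lewis acids;
- the hydroquinone monomethyl ether is oxidised to a quinone by strong oxidants;
- hot base can close the ortho-hydroxy/ortho'-methoxy benzophenone to a xanthone.

The feature that opens the plan is that ring B is a 4-methoxyphenol. The C5–OCH3 carbon is flanked by the H/CH3 edge (C3–C4) on one side and by the edge carrying the two carbon substituents (C6–C1) on the other, and the C2–OH carbon closes the ring between C1 and C3. This is the pattern a Dötz benzannulation delivers: C5 and its OCH3 from a methoxycarbene carbon, C4/C3 from an isopropenyl group, C2–OH from a CO ligand, and C6/C1 from an alkyne.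

## Retrosynthesis

**Ring B (10 ⇒ 9 ⇒ 5 + 8).** Three ring bonds are cut: C5–C6, C1–C2 and C2–C3. Target 10 is the metal-free form of the tricarbonylchromium arene complex 9, which comes from the isopropenyl(methoxy)carbene complex 5 and the ynone 8. The other way of mapping the ring onto this reaction would make the C3–C4 edge the alkyne. That mapping is rejected because the methyl group would then sit next to the phenol carbon, not next to the methoxy carbon. The chosen cut removes the whole pentasubstituted ring, the para O/O differentiation and the attachment of the hindered ketone in one operation. The precursors are an acyclic C14 ynone and a four-carbon carbene complex. The forward reaction must insert the alkyne so that the aroyl-bearing carbon takes up CO, and it must tolerate the acetate.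

**Ynone (8 ⇒ 6 + 7).** The C(=O)–C(sp) bond is cut, giving 2,6-dimethoxybenzoyl chloride 6 and propargyl acetate 7. Cutting the aryl–C(=O) bond instead would require an aryl nucleophile and a protected, activated butynoic acid, which costs extra steps and protecting-group changes. The forward reaction is a palladium/copper-catalysed acylation of the terminal alkyne under nearly neutral conditions, so the acetate is already in place.

**Carbene complex (5 ⇒ 4 ⇒ 3 + 2; 3 ⇒ 1).** The O–CH3 bond and the bond between the carbene carbon and the isopropenyl carbon are cut. Complex 5 is the O-methylation product of the lithium acylchromate 4. Acylate 4 arises from isopropenyllithium 3 and a carbonyl ligand of hexacarbonylchromium 2, and 3 comes from 2-bromopropene 1 by halogen–lithium exchange. This is the classical Fischer sequence; it asks only for a clean exchange and a hard methylating agent.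

## Roads not taken

**Alternative 1:** the obvious cut is the bond between the ketone carbon and ring A. 2,6-Dimethoxyphenyllithium A1 would add to the protected phthalide A2 to give the hydroxy ketone A3 (in equilibrium with its lactol), followed by acetylation and removal of the methoxymethyl group to reach 10.
- The whole difficulty moves into A2, a pentasubstituted arene that needs a long sequence of aromatic substitutions and a differentiation of the hydroquinone oxygens.
- The addition must build a tetra-ortho-substituted ketone from a hindered nucleophile.
- The last acid-mediated deprotection puts the benzylic acetate at risk.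
- The chosen plan makes ring B and its link to the ketone in one step, with no protecting group.

**Alternative 2:** cut the C1–C(=O) bond and form it by an anionic Fries rearrangement. Halogen–lithium exchange on the bromoaryl ester A4 would trigger a 1,3 O-to-C acyl shift to give the ortho-hydroxybenzophenone A5, followed by desilylation and acetylation.
- A4 is a hexasubstituted benzene and is harder to make than the target ring itself.
- The bromine is needed because a Lewis-acid Fries rearrangement could not distinguish C1 from C3 and would cleave the methyl ethers.
- The end game must acetylate a primary alcohol that sits next to a ketone and a free phenol.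
- Nothing in this route builds ring B.

**Alternative 3:** make ring B from another ring. An inverse-demand Diels–Alder reaction of the 3-aroyl-2-pyrone A6 with the ynol ether A7, followed by decarboxylative aromatisation, would be short.
- The polarity is wrong: the nucleophilic carbon of A7 (the one bearing CH2OAc) bonds to C6 of the pyrone, so the methoxy carbon ends up next to the aroyl-bearing carbon. The expected product is the regioisomer A8, with OCH3 and CH2OAc exchanged.
- A7 is a labile ynol ether, and the 4-hydroxy group makes A6 a poor electron-deficient diene.
- In the chosen benzannulation the steric rule works in the required direction.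

Key step: step 3

## Route

Remark: the target has no stereocentre, so no stereochemical assumption is needed. In the SMILES each CO ligand is written as Cr=C=O, and an η6-arene complex is written as the arene plus a Cr(CO)3 fragment.

Step 1
Reactants: 1 2-bromopropene; 2 hexacarbonylchromium Cr(CO)6
Product: 5 pentacarbonyl(1-methoxy-2-methylprop-2-en-1-ylidene)chromium, via isopropenyllithium 3 (not isolated), via lithium acylchromate 4 (not isolated)
Conditions: t-BuLi (2 equiv), THF, −78 °C; then Cr(CO)6, THF, 0 °C to rt; then Me3OBF4, CH2Cl2, 0 °C to rt
Reagents that add atoms: trimethyloxonium tetrafluoroborate, C[O+](C)C.F[B-](F)(F)F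
Why: Fischer carbene complex synthesis: halogen–lithium exchange, addition of the vinyllithium to a CO ligand of Cr(CO)6, and O-methylation of the acylate by a hard oxonium salt; this is the standard preparation of alkenyl(methoxy)carbene complexes.

Step 2
Reactants: 6 2,6-dimethoxybenzoyl chloride; 7 prop-2-yn-1-yl acetate
Product: 8 4-(2,6-dimethoxyphenyl)-4-oxobut-2-yn-1-yl acetate
Conditions: PdCl2(PPh3)2 (2 mol %), CuI (4 mol %), Et3N (1.2 equiv), THF, rt
Reagents that add atoms: none
Why: Acyl Sonogashira coupling: the aroyl chloride adds oxidatively to zerovalent palladium formed in the flask, the copper acetylide of 7 transmetalates, and reductive elimination gives the ynone; the acid chloride has no α-hydrogen, and one equivalent of tertiary amine at room temperature should leave the acetate and the ynone intact.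

Step 3
Reactants: 5 pentacarbonyl(1-methoxy-2-methylprop-2-en-1-ylidene)chromium; 8 4-(2,6-dimethoxyphenyl)-4-oxobut-2-yn-1-yl acetate
Product: 10 preacredinone A = [2-(2,6-dimethoxybenzoyl)-3-hydroxy-6-methoxy-5-methylphenyl]methyl acetate, via tricarbonylchromium arene complex 9 (not isolated)
Conditions: 5 (1.5 equiv), THF (0.05 M), 50 °C, Ar; then air, Et2O, rt
Reagents that add atoms: none
Why: Dötz benzannulation, a formal (3+2+1) assembly of ring B in the coordination sphere of chromium. Thermal loss of one CO from 5 lets 8 coordinate and insert into the Cr=C bond, so that the carbene carbon (future C5 with its OCH3) bonds to the alkyne carbon bearing CH2OAc (future C6) and the aroyl-bearing carbon (future C1) becomes the new carbene carbon. A CO ligand then inserts at that carbon to give a chromium-bound dienylketene whose ketene carbon is the future C2, a 6π electrocyclic closure between this carbon and the terminal CH2 of the isopropenyl unit (future C3) forms the six-membered carbocycle, and tautomerisation of the cyclohexadienone gives the phenol as its Cr(CO)3 complex 9, which air frees from the metal. The closest known reaction type is the benzannulation of alkenyl(methoxy)carbene complexes of chromium with alkynyl ketones, in which the larger alkyne substituent ends up next to the CO-derived carbon. The selectivity needed is therefore the direction of alkyne insertion, and it should be secured by the 2,6-dimethoxybenzoyl group, whose di-ortho-substituted ring is twisted out of the carbonyl plane and is much bulkier than the primary CH2OAc group that must take the crowded central position of the vinylcarbene intermediate. Phenol formation, as opposed to five-membered ring formation, is favoured by chromium, by an alkenyl complex with an unsubstituted terminal carbon, and by a moderately coordinating solvent at high dilution. The step differentiates the two para oxygens without a protecting group (C5–O arrives methylated, C2–O arrives as the free hydrogen-bonded phenol) and forms no stereocentre. The neutral conditions should leave the benzylic acetate, the aryl methyl ethers and the ketone untouched.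

## Compound list

1 | 2-bromopropene | CC(Br)=C | starting material
2 | hexacarbonylchromium Cr(CO)6 | O=C=[Cr](=C=O)(=C=O)(=C=O)(=C=O)=C=O | starting material
3 | isopropenyllithium (prop-1-en-2-yllithium) | [Li]C(C)=C | intermediate
4 | lithium pentacarbonyl(2-methylprop-2-enoyl)chromate | [Li+].[O-]C(C(C)=C)=[Cr](=C=O)(=C=O)(=C=O)(=C=O)=C=O | intermediate
5 | pentacarbonyl(1-methoxy-2-methylprop-2-en-1-ylidene)chromium | COC(C(C)=C)=[Cr](=C=O)(=C=O)(=C=O)(=C=O)=C=O | intermediate
6 | 2,6-dimethoxybenzoyl chloride | COc1cccc(OC)c1C(Cl)=O | starting material
7 | prop-2-yn-1-yl acetate (propargyl acetate) | C#CCOC(C)=O | starting material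
8 | 4-(2,6-dimethoxyphenyl)-4-oxobut-2-yn-1-yl acetate | COc1cccc(OC)c1C(=O)C#CCOC(C)=O | intermediate
9 | tricarbonylchromium η6 complex of 10 (Cr(CO)3 on ring B) | COc1cccc(OC)c1C(=O)c1c(O)cc(C)c(OC)c1COC(C)=O.O=C=[Cr](=C=O)=C=O | intermediate
10 | preacredinone A, [2-(2,6-dimethoxybenzoyl)-3-hydroxy-6-methoxy-5-methylphenyl]methyl acetate | COc1cccc(OC)c1C(=O)c1c(O)cc(C)c(OC)c1COC(C)=O | target

## Step count and risks

Total steps: 3. Longest linear sequence: 2 (step 1 or step 2, then step 3).

**Step 3 (key step).**
- What may go wrong: the alkyne may insert the wrong way, so that the acetoxymethyl-bearing carbon takes up CO. The aroyl carbon attached to the alkyne is trigonal, and the electronic preference of an ynone (conjugation of the acyl group with the methoxy-substituted double bond when it sits at the central position) opposes the steric preference.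
- The electron-poor alkyne may also insert slowly, which would allow thermal decay of 5 and incorporation of a second alkyne.
- The chromium-bound acylketene may be diverted before the electrocyclic closure.
- Fallback (from 8, back at 10): the ketone is carried through the benzannulation in masked, non-conjugated form.
  - Luche reduction of 8 (NaBH4, CeCl3·7H2O, MeOH, −78 °C) should give racemic 4-(2,6-dimethoxyphenyl)-4-hydroxybut-2-yn-1-yl acetate F1.
  - Silylation (TBSCl, imidazole, DMF) should give racemic 4-(tert-butyldimethylsilyloxy)-4-(2,6-dimethoxyphenyl)but-2-yn-1-yl acetate F2.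
  - Benzannulation of F2 with 5 (THF, 50 °C) now involves an electron-neutral alkyne with a branched secondary substituent against a primary one. It should give the tricarbonylchromium arene complex F3 and, after exposure to air, racemic {2-[(tert-butyldimethylsilyloxy)(2,6-dimethoxyphenyl)methyl]-3-hydroxy-6-methoxy-5-methylphenyl}methyl acetate F4.
  - Desilylation (HF·pyridine, THF, 0 °C) should give racemic {2-[(2,6-dimethoxyphenyl)(hydroxy)methyl]-3-hydroxy-6-methoxy-5-methylphenyl}methyl acetate F5.
  - Benzylic oxidation (activated MnO2, CH2Cl2, rt) removes the stereocentre and returns to 10.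

**Step 2.**
- What may go wrong: transmetalation and reductive elimination at the di-ortho-substituted aroylpalladium intermediate may be slow. Copper-mediated oxidative dimerisation of 7 and decarbonylation could then compete, and amine or chloride could add to the ynone once it has formed.
- Fallback (from 6, back at 8): the C(=O)–C(sp) bond is made by adding an alkynyllithium to an amide.
  - Amidation of 6 (MeNHOMe·HCl, pyridine, CH2Cl2, 0 °C) should give 2,6-dimethoxy-N-methoxy-N-methylbenzamide F6.
  - Commercial tert-butyldimethyl(prop-2-yn-1-yloxy)silane F7 is deprotonated (n-BuLi, THF, −78 °C) to [3-(tert-butyldimethylsilyloxy)prop-1-yn-1-yl]lithium F8.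
  - Addition of F8 to F6 should give, after work-up, 4-(tert-butyldimethylsilyloxy)-1-(2,6-dimethoxyphenyl)but-2-yn-1-one F9.
  - Desilylation (HF·pyridine, THF, 0 °C) should give 1-(2,6-dimethoxyphenyl)-4-hydroxybut-2-yn-1-one F10.
  - Acetylation (Ac2O, pyridine, CH2Cl2, 0 °C) returns to 8.

**Step 1.**
- What may go wrong: O-methylation of the ambident acylate may be incomplete, and the volatile, air-sensitive complex may be lost by hydrolysis or oxidation during isolation. By-products of an incomplete halogen–lithium exchange would be carried along.
- Fallback (from 4, back at 5): O-alkylation is replaced by acylation and alcoholysis through a purifiable salt.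
  - The crude acylate 4 is taken up in water and precipitated with Me4NBr as tetramethylammonium pentacarbonyl(2-methylprop-2-enoyl)chromate F11, a storable solid.
  - Acetyl bromide (CH2Cl2, −40 °C) should convert F11 into pentacarbonyl(1-acetoxy-2-methylprop-2-en-1-ylidene)chromium F12, which is not isolated.
  - Methanol (−40 °C to rt) exchanges the acyloxy group and returns to 5.

## Further compounds

F1 | step 3 | 4-(2,6-dimethoxyphenyl)-4-hydroxybut-2-yn-1-yl acetate (racemic) | COc1cccc(OC)c1C(O)C#CCOC(C)=O
F2 | step 3 | 4-(tert-butyldimethylsilyloxy)-4-(2,6-dimethoxyphenyl)but-2-yn-1-yl acetate (racemic) | COc1cccc(OC)c1C(O[Si](C)(C)C(C)(C)C)C#CCOC(C)=O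
F3 | step 3 | tricarbonylchromium η6 complex of F4 (racemic) | COc1cccc(OC)c1C(O[Si](C)(C)C(C)(C)C)c1c(O)cc(C)c(OC)c1COC(C)=O.O=C=[Cr](=C=O)=C=O
F4 | step 3 | {2-[(tert-butyldimethylsilyloxy)(2,6-dimethoxyphenyl)methyl]-3-hydroxy-6-methoxy-5-methylphenyl}methyl acetate (racemic) | COc1cccc(OC)c1C(O[Si](C)(C)C(C)(C)C)c1c(O)cc(C)c(OC)c1COC(C)=O
F5 | step 3 | {2-[(2,6-dimethoxyphenyl)(hydroxy)methyl]-3-hydroxy-6-methoxy-5-methylphenyl}methyl acetate (racemic) | COc1cccc(OC)c1C(O)c1c(O)cc(C)c(OC)c1COC(C)=O
F6 | step 2 | 2,6-dimethoxy-N-methoxy-N-methylbenzamide | COc1cccc(OC)c1C(=O)N(C)OC
F7 | step 2 | tert-butyldimethyl(prop-2-yn-1-yloxy)silane | C#CCO[Si](C)(C)C(C)(C)C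
F8 | step 2 | [3-(tert-butyldimethylsilyloxy)prop-1-yn-1-yl]lithium | [Li]C#CCO[Si](C)(C)C(C)(C)C
F9 | step 2 | 4-(tert-butyldimethylsilyloxy)-1-(2,6-dimethoxyphenyl)but-2-yn-1-one | COc1cccc(OC)c1C(=O)C#CCO[Si](C)(C)C(C)(C)C
F10 | step 2 | 1-(2,6-dimethoxyphenyl)-4-hydroxybut-2-yn-1-one | COc1cccc(OC)c1C(=O)C#CCO
F11 | step 1 | tetramethylammonium pentacarbonyl(2-methylprop-2-enoyl)chromate | C[N+](C)(C)C.[O-]C(C(C)=C)=[Cr](=C=O)(=C=O)(=C=O)(=C=O)=C=O
F12 | step 1 | pentacarbonyl(1-acetoxy-2-methylprop-2-en-1-ylidene)chromium | CC(=O)OC(C(C)=C)=[Cr](=C=O)(=C=O)(=C=O)(=C=O)=C=O
A1 | alternative 1 | 2,6-dimethoxyphenyllithium | [Li]c1c(OC)cccc1OC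
A2 | alternative 1 | 4-methoxy-7-(methoxymethoxy)-5-methyl-2-benzofuran-1(3H)-one | O=C1OCc2c(OC)c(C)cc(OCOC)c12
A3 | alternative 1 | (2,6-dimethoxyphenyl)[2-(hydroxymethyl)-3-methoxy-6-(methoxymethoxy)-4-methylphenyl]methanone | COc1cccc(OC)c1C(=O)c1c(OCOC)cc(C)c(OC)c1CO
A4 | alternative 2 | 2-bromo-3-[(tert-butyldimethylsilyloxy)methyl]-4-methoxy-5-methylphenyl 2,6-dimethoxybenzoate | COc1cccc(OC)c1C(=O)Oc1cc(C)c(OC)c(CO[Si](C)(C)C(C)(C)C)c1Br
A5 | alternative 2 | {2-[(tert-butyldimethylsilyloxy)methyl]-6-hydroxy-3-methoxy-4-methylphenyl}(2,6-dimethoxyphenyl)methanone | COc1cccc(OC)c1C(=O)c1c(O)cc(C)c(OC)c1CO[Si](C)(C)C(C)(C)C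
A6 | alternative 3 | 3-(2,6-dimethoxybenzoyl)-4-hydroxy-6-methyl-2H-pyran-2-one | COc1cccc(OC)c1C(=O)C1=C(O)C=C(C)OC1=O
A7 | alternative 3 | 3-methoxyprop-2-yn-1-yl acetate | COC#CCOC(C)=O
A8 | alternative 3 | [3-(2,6-dimethoxybenzoyl)-4-hydroxy-2-methoxy-6-methylphenyl]methyl acetate | COc1cccc(OC)c1C(=O)c1c(O)cc(C)c(COC(C)=O)c1OC
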